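The α‑methylene‑γ‑lactone (ring O–C2–C1–C15–C16, exocyclic C17) is disconnected at C1–C15 and C15=C17. The feature exploited is that the C1–C15 bond and the C14–O bond lie on adjacent carbons of the 14‑membered carbocycle in exactly the relationship left by backside opening of a cis‑C1/C14 epoxide. The precursor is therefore the macrocyclic 1,14:3,4‑bis‑epoxide carrying a diethylphosphonoacetate on O2. One base treatment closes the lactone by carbanion attack at C1, fixes the C1 stereocentre, liberates the C14 hydroxyl, and lets the resulting lactone phosphonate olefinate formaldehyde to install C17. Acetylation then gives the target.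

Key step: step 12

Remark: carbocycle atoms are numbered C1–C14 (C1 lactone β‑carbon, C2 lactone O–CH, C3/C4 epoxide, methyls on C4, C8 and C12, C14 the acetoxy carbon) and the lactone carbons C15 (α), C16 (C=O), C17 (=CH2); the target is read as (1R,2S,3R,4R,14S,7E,11E), and oxidants or halogen donors that deliver only heteroatoms are treated as reagents without compound numbers.

Step 1
Reactants: 1 (2E,6E)-farnesol; 2 tert-butyldimethylsilyl chloride
Product: 3 (2E,6E)-farnesyl tert-butyldimethylsilyl ether
Conditions: TBSCl, imidazole, DMF, 0 °C → rt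
Reagents that add atoms: 2 tert-butyldimethylsilyl chloride, CC(C)(C)[Si](C)(C)Cl
Why: Standard silylation of the primary allylic alcohol gives an ether that survives allylic oxidation, bromination and Grignard chemistry.

Step 2
Reactants: 3 farnesyl TBS ether
Product: 4 (2E,6E,10E)-12-(tert-butyldimethylsilyloxy)-2,6,10-trimethyldodeca-2,6,10-trien-1-ol
Conditions: SeO2 (0.1 equiv), t-BuOOH, salicylic acid (0.1 equiv), CH2Cl2, 0 °C → rt, stopped at partial conversion
Reagents that add atoms: selenium dioxide (catalytic oxygen carrier), O=[Se]=O; tert-butyl hydroperoxide (terminal oxygen source), CC(C)(C)OO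
Why: Catalytic SeO2/t-BuOOH allylic hydroxylation (ene reaction, then [2,3]-sigmatropic shift) should attack the E-methyl of the terminal, most electron-rich trisubstituted olefin and give the E-allylic alcohol, with unreacted 3 recycled.

Step 3
Reactants: 4 terminal allylic alcohol
Product: 5 (2E,6E,10E)-12-bromo-3,7,11-trimethyldodeca-2,6,10-trien-1-yl tert-butyldimethylsilyl ether
Conditions: CBr4, PPh3, 2,6-lutidine, CH2Cl2, −20 → 0 °C
Reagents that add atoms: carbon tetrabromide, BrC(Br)(Br)Br
Why: Appel bromination converts the primary allylic alcohol into the bromide under neutral conditions, without allylic transposition or loss of the silyl ether.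

Step 4
Reactants: 5 allylic bromide; 6 vinylmagnesium bromide
Product: 7 tert-butyldimethylsilyl ether of (2E,6E,10E)-3,7,11-trimethyltetradeca-2,6,10,13-tetraen-1-ol
Conditions: vinylMgBr, CuI (10 mol%), THF, −40 → 0 °C
Reagents that add atoms: 6 vinylmagnesium bromide, C=C[Mg]Br
Why: Copper-catalysed Grignard–allylic halide coupling should substitute directly at the primary carbon with retention of the E-olefin, forming the C13–C14 bond of the skipped diene.

Step 5
Reactants: 7 silyl ether
Product: 8 (2E,6E,10E)-3,7,11-trimethyltetradeca-2,6,10,13-tetraen-1-ol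
Conditions: Bu4NF, THF, 0 °C → rt
Reagents that add atoms: none
Why: Fluoride-mediated desilylation frees the allylic alcohol that directs the next epoxidation.

Step 6
Reactants: 8 tetraenol
Product: 9 [(2R,3R)-3-methyl-3-[(3E,7E)-4,8-dimethylundeca-3,7,10-trien-1-yl]oxiran-2-yl]methanol
Conditions: Ti(OiPr)4 (10 mol%), D-(−)-diisopropyl tartrate (12 mol%), t-BuOOH, 4 Å MS, CH2Cl2, −20 °C
Reagents that add atoms: tert-butyl hydroperoxide, CC(C)(C)OO
Why: Sharpless asymmetric epoxidation acts only on the allylic-alcohol olefin, and the D-(−)-tartrate ligand delivers oxygen to the face that gives the (2R,3R)-epoxy alcohol, which sets C3(R) and C4(R) of the target.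

Step 7
Reactants: 9 epoxy alcohol
Product: 10 (2S,3R)-3-methyl-3-[(3E,7E)-4,8-dimethylundeca-3,7,10-trien-1-yl]oxirane-2-carbaldehyde
Conditions: TEMPO (10 mol%), PhI(OAc)2, CH2Cl2, rt; used crude
Reagents that add atoms: none
Why: TEMPO-catalysed oxidation with PhI(OAc)2 stops at the aldehyde and is mild enough for the epoxide and the four olefins.

Step 8
Reactants: 10 epoxy aldehyde; 6 vinylmagnesium bromide
Product: 11 (1R)-1-[(2R,3R)-3-methyl-3-[(3E,7E)-4,8-dimethylundeca-3,7,10-trien-1-yl]oxiran-2-yl]prop-2-en-1-ol (carbinol erythro to the oxirane)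
Conditions: vinylMgBr, THF, −78 °C; chromatographic removal of the threo isomer
Reagents that add atoms: 6 vinylmagnesium bromide, C=C[Mg]Br
Why: Grignard addition to the α,β-epoxy aldehyde under Felkin–Anh/Cornforth control (C=O anti to the oxirane C–O, attack past H3 and away from C4 with its cis-methyl) should favour the erythro carbinol and set C2 as R.

Step 9
Reactants: 11 acyclic epoxy dienol
Product: 12 (2R,3R,4R,1Z,7E,11E)-3,4-epoxy-4,8,12-trimethylcyclotetradeca-1(14),7,11-trien-2-ol (14-membered carbocycle with Z olefin C1=C14)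
Conditions: Ru(κ2-O2NO)(=CH-C6H4-2-OiPr)(κ2-C,C-NHC) [NHC = cyclometalated 1-adamantyl-3-(2,6-diisopropylphenyl)imidazolin-2-ylidene] (7.5 mol%), ClCH2CH2Cl (2 mM), 50 °C, static vacuum
Reagents that add atoms: none
Why: In this Z-selective ring-closing metathesis the cyclometalated ruthenium catalyst loads on the unhindered C14 terminus, ignores the trisubstituted olefins and closes the 14-membered ring through a side-bound metallacyclobutane that holds both ring substituents on one side, which should give the Z C1=C14 olefin at high dilution.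

Step 10
Reactants: 12 macrocyclic Z-allylic alcohol
Product: 13 (1R,2R,3R,4R,14S,7E,11E)-1,14:3,4-diepoxy-4,8,12-trimethylcyclotetradeca-7,11-dien-2-ol (cis C1–C14 epoxide threo to the C2 hydroxyl)
Conditions: VO(acac)2 (5 mol%), t-BuOOH, CH2Cl2, 0 °C
Reagents that add atoms: tert-butyl hydroperoxide, CC(C)(C)OO
Why: Vanadium-catalysed hydroxyl-directed epoxidation touches only the allylic olefin, and allylic 1,3-strain in the Z-allylic alcohol (H2 in the olefin plane) together with peripheral attack on the macrocycle should place oxygen on the face of the C2 hydroxyl, giving the threo cis-epoxide with C1(R) and C14(S).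

Step 11
Reactants: 13 bis-epoxy alcohol; 14 diethylphosphonoacetic acid
Product: 15 (1S,2S,3R,4R,14S,7E,11E)-1,14:3,4-diepoxy-4,8,12-trimethylcyclotetradeca-7,11-dien-2-yl 2-(diethoxyphosphoryl)acetate
Conditions: PPh3, DIAD, (EtO)2P(O)CH2CO2H, toluene, 0 °C → rt
Reagents that add atoms: 14 diethylphosphonoacetic acid, CCOP(=O)(OCC)CC(=O)O
Why: Mitsunobu esterification with the acidic phosphonoacetic acid proceeds by SN2 displacement of the oxyphosphonium ion, inverting C2 from R to S while installing the tether, so that the ester oxygen becomes erythro to the 1,14-epoxide and threo to the 3,4-epoxide.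

Step 12
Reactants: 15 bis-epoxy phosphonoacetate; 16 formaldehyde (as paraformaldehyde)
Product: 18 14-O-deacetyl α-methylene lactone (free C14 alcohol), via α-phosphono lactone 17 (not isolated)
Conditions: NaH (1.05 equiv), THF, 0 → 45 °C; then (CH2O)n, 45 °C
Reagents that add atoms: 16 formaldehyde (paraformaldehyde), C=O
Why: NaH deprotonates the phosphonoacetate and, on warming, C15 attacks C1 from the side opposite the C1–O bond of the cis-epoxide, so that C1–C15 forms with inversion at C1 while C14 keeps its oxygen and configuration; proton transfer from the acidic α-phosphono lactone 17 to the C14 alkoxide then gives the lactone phosphonate anion, which undergoes Horner–Wadsworth–Emmons olefination with formaldehyde to create C15=C17. The closest known reaction types are the opening of epoxides by phosphonoacetate anions on the way to α-phosphono-γ-lactones, the intramolecular C-alkylation of ester-tethered phosphonoacetates and epoxy-nitrile-type cyclisations, combined with the standard formaldehyde methylenation of α-phosphono lactones. The lactone ring (O–C2–C1–C15–C16) closes in a 5-exo-tet mode with the breaking C1–O bond outside the new ring, and because the carbanion is held mainly by the exocyclic phosphoryl group the endocyclic ester need not stay coplanar, which avoids the poor geometry of a purely enolate-based five-ring alkylation. The only new stereocentre, C1, is set as R by the stereospecific backside displacement on the (1S,14S)-epoxide from the 2S tether, which leads to the trans-fused lactone (H1 and H2 anti). Selectivity is needed against 6-endo attack at C14 and 5-exo attack at C3 of the other epoxide: C1 is favoured because the erythro C2–O/C1–O arrangement lets C3 and C14 stay anti across C2–C1 with H2 over the oxirane, whereas attack at C3 (threo arrangement) would force C1 over the trisubstituted oxirane into a cis-fused lactone and is further hindered by the fully substituted C4 beside it. One equivalent of base and a moderate temperature keep the C14 oxygen protonated after ring closure, which guards against acyl or phosphoryl transfer to O14.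

Step 13
Reactants: 18 C14 alcohol; 19 acetic anhydride
Product: 20 target, (1R,2S,3R,4R,14S,7E,11E)-14-acetoxy-3,4-epoxy α-methylene-γ-lactone (CNP0294029.1)
Conditions: Ac2O, pyridine, DMAP (cat.), CH2Cl2, 0 °C → rt
Reagents that add atoms: 19 acetic anhydride, CC(=O)OC(C)=O
Why: DMAP-catalysed acetylation of the secondary C14 alcohol is a routine esterification that leaves the epoxide and the methylene lactone untouched.

Compound list
1 | (2E,6E)-farnesol | CC(C)=CCC/C(C)=C/CC/C(C)=C/CO | starting material
2 | tert-butyldimethylsilyl chloride | CC(C)(C)[Si](C)(C)Cl | starting material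
3 | (2E,6E)-farnesyl tert-butyldimethylsilyl ether | CC(C)=CCC/C(C)=C/CC/C(C)=C/CO[Si](C)(C)C(C)(C)C | intermediate
4 | (2E,6E,10E)-12-(tert-butyldimethylsilyloxy)-2,6,10-trimethyldodeca-2,6,10-trien-1-ol | OC/C(C)=C/CC/C(C)=C/CC/C(C)=C/CO[Si](C)(C)C(C)(C)C | intermediate
5 | (2E,6E,10E)-12-bromo-3,7,11-trimethyldodeca-2,6,10-trien-1-yl tert-butyldimethylsilyl ether | BrC/C(C)=C/CC/C(C)=C/CC/C(C)=C/CO[Si](C)(C)C(C)(C)C | intermediate
6 | vinylmagnesium bromide | C=C[Mg]Br | starting material
7 | tert-butyldimethylsilyl ether of (2E,6E,10E)-3,7,11-trimethyltetradeca-2,6,10,13-tetraen-1-ol | C=CC/C(C)=C/CC/C(C)=C/CC/C(C)=C/CO[Si](C)(C)C(C)(C)C | intermediate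
8 | (2E,6E,10E)-3,7,11-trimethyltetradeca-2,6,10,13-tetraen-1-ol | C=CC/C(C)=C/CC/C(C)=C/CC/C(C)=C/CO | intermediate
9 | [(2R,3R)-3-methyl-3-[(3E,7E)-4,8-dimethylundeca-3,7,10-trien-1-yl]oxiran-2-yl]methanol | C=CC/C(C)=C/CC/C(C)=C/CC[C@@]1(C)O[C@@H]1CO | intermediate
10 | (2S,3R)-3-methyl-3-[(3E,7E)-4,8-dimethylundeca-3,7,10-trien-1-yl]oxirane-2-carbaldehyde | C=CC/C(C)=C/CC/C(C)=C/CC[C@@]1(C)O[C@@H]1C=O | intermediate
11 | (1R)-1-[(2R,3R)-3-methyl-3-[(3E,7E)-4,8-dimethylundeca-3,7,10-trien-1-yl]oxiran-2-yl]prop-2-en-1-ol (erythro) | C=CC/C(C)=C/CC/C(C)=C/CC[C@@]1(C)O[C@@H]1[C@H](O)C=C | intermediate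
12 | (2R,3R,4R,1Z,7E,11E)-3,4-epoxy-4,8,12-trimethylcyclotetradeca-1(14),7,11-trien-2-ol | O[C@@H]2/C=C\C/C(C)=C/CC/C(C)=C/CC[C@@]1(C)O[C@H]21 | intermediate
13 | (1R,2R,3R,4R,14S,7E,11E)-1,14:3,4-diepoxy-4,8,12-trimethylcyclotetradeca-7,11-dien-2-ol | O[C@@H]2[C@H]3O[C@H]3C/C(C)=C/CC/C(C)=C/CC[C@@]1(C)O[C@H]21 | intermediate
14 | diethylphosphonoacetic acid | CCOP(=O)(OCC)CC(=O)O | starting material
15 | (1S,2S,3R,4R,14S,7E,11E)-1,14:3,4-diepoxy-4,8,12-trimethylcyclotetradeca-7,11-dien-2-yl 2-(diethoxyphosphoryl)acetate (key-step precursor) | CCOP(=O)(OCC)CC(=O)O[C@H]2[C@H]3O[C@H]3C/C(C)=C/CC/C(C)=C/CC[C@@]1(C)O[C@H]21 | intermediate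
16 | formaldehyde (used as paraformaldehyde) | C=O | starting material
17 | α-phosphono lactone: trans-fused γ-lactone O–C2–C1–C15–C16 with P(O)(OEt)2 on C15 and free C14-OH, (1R,2S,3R,4R,14S), C15 unassigned, present as its sodium salt | CCOP(=O)(OCC)C1C(=O)O[C@H]2[C@H]1[C@@H](O)C/C(C)=C/CC/C(C)=C/CC[C@@]1(C)O[C@H]21 | intermediate
18 | 14-O-deacetyl target, (1R,2S,3R,4R,14S,7E,11E) α-methylene lactone with free C14-OH | C=C1C(=O)O[C@H]2[C@H]1[C@@H](O)C/C(C)=C/CC/C(C)=C/CC[C@@]1(C)O[C@H]21 | intermediate
19 | acetic anhydride | CC(=O)OC(C)=O | starting material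
20 | CNP0294029.1, (1R,2S,3R,4R,14S,7E,11E)-14-acetate | C=C1C(=O)O[C@H]2[C@H]1[C@@H](OC(C)=O)C/C(C)=C/CC/C(C)=C/CC[C@@]1(C)O[C@H]21 | target

Total step count: 13. Longest linear sequence: 13 steps from 1.

Steps most likely to fail

1. Step 12 (key step). Risk: the tethered carbanion may open the wrong oxirane carbon, or the freed C14 alkoxide may attack phosphorus before proton transfer, so that olefination is lost. Fallback: setting out from 13, Mitsunobu esterification with monoallyl malonate (PPh3, DIAD, toluene) would give the C2-inverted allyl malonate F1. NaH in THF would then effect the classical malonate opening of the C1–C14 oxirane at C1 to give the α-(allyloxycarbonyl) lactone F2, which carries no phosphorus electrophile and would be taken on crude. Pd(PPh3)4 with morpholine would release the α-carboxy lactone F3, and aqueous formaldehyde with diethylamine would bring about decarboxylative Mannich methylenation, rejoining the route at 18.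

2. Step 9. Risk: erosion of Z control, migration of the skipped diene or oligomerisation at the dilution needed. Fallback: setting out from 5, CuI-catalysed coupling with 1-propynylmagnesium bromide would give the silyl-protected enyne F4. Desilylation with Bu4NF would give the enynol F5, Sharpless epoxidation with D-(−)-diisopropyl tartrate the epoxy alcohol F6, and TEMPO/PhI(OAc)2 oxidation the epoxy aldehyde F7. Addition of 1-propynylmagnesium bromide would give the erythro diyne carbinol F8. Ring-closing alkyne metathesis with [Mo(≡C-C6H4-4-OMe)(OSiPh3)3] and 5 Å sieves in toluene would give the cycloalkynol F9, and semihydrogenation over Pd/CaCO3 poisoned with Pb(OAc)2 and quinoline would fix the Z geometry and return to the route at 12.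

3. Step 11. Risk: slow displacement at a carbinol flanked by two oxiranes, with elimination or acyl transfer with retention competing. Fallback: setting out from 13, Dess–Martin oxidation would give the bis-epoxy ketone F10. Chelation-controlled reduction with Zn(BH4)2 in Et2O is expected to give the C2-epimeric (2S) alcohol F11, since hydride should arrive anti to the less hindered 1,14-oxirane held in the zinc chelate. Carbodiimide esterification of F11 with 14 (DIC, DMAP, CH2Cl2), which retains configuration, would rejoin the route at 15, and any 13 re-formed in the reduction would be recycled.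

Further compounds
F1 | step 12 | allyl (1S,2S,3R,4R,14S,7E,11E)-1,14:3,4-diepoxy-4,8,12-trimethylcyclotetradeca-7,11-dien-2-yl malonate | C=CCOC(=O)CC(=O)O[C@H]2[C@H]3O[C@H]3C/C(C)=C/CC/C(C)=C/CC[C@@]1(C)O[C@H]21
F2 | step 12 | α-(allyloxycarbonyl) trans-fused lactone with free C14-OH (C15 unassigned) | C=CCOC(=O)C1C(=O)O[C@H]2[C@H]1[C@@H](O)C/C(C)=C/CC/C(C)=C/CC[C@@]1(C)O[C@H]21
F3 | step 12 | α-carboxy trans-fused lactone with free C14-OH (C15 unassigned) | OC(=O)C1C(=O)O[C@H]2[C@H]1[C@@H](O)C/C(C)=C/CC/C(C)=C/CC[C@@]1(C)O[C@H]21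
F4 | step 9 | tert-butyldimethylsilyl ether of (2E,6E,10E)-3,7,11-trimethylpentadeca-2,6,10-trien-13-yn-1-ol | CC#CC/C(C)=C/CC/C(C)=C/CC/C(C)=C/CO[Si](C)(C)C(C)(C)C
F5 | step 9 | (2E,6E,10E)-3,7,11-trimethylpentadeca-2,6,10-trien-13-yn-1-ol | CC#CC/C(C)=C/CC/C(C)=C/CC/C(C)=C/CO
F6 | step 9 | [(2R,3R)-3-methyl-3-[(3E,7E)-4,8-dimethyldodeca-3,7-dien-10-yn-1-yl]oxiran-2-yl]methanol | CC#CC/C(C)=C/CC/C(C)=C/CC[C@@]1(C)O[C@@H]1CO
F7 | step 9 | (2S,3R)-3-methyl-3-[(3E,7E)-4,8-dimethyldodeca-3,7-dien-10-yn-1-yl]oxirane-2-carbaldehyde | CC#CC/C(C)=C/CC/C(C)=C/CC[C@@]1(C)O[C@@H]1C=O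
F8 | step 9 | erythro 1-[(2R,3R)-3-methyl-3-[(3E,7E)-4,8-dimethyldodeca-3,7-dien-10-yn-1-yl]oxiran-2-yl]but-2-yn-1-ol | CC#CC/C(C)=C/CC/C(C)=C/CC[C@@]1(C)O[C@@H]1[C@H](O)C#CC
F9 | step 9 | (2R,3R,4R,7E,11E)-3,4-epoxy-4,8,12-trimethylcyclotetradeca-7,11-dien-1(14)-yn-2-ol | O[C@@H]2C#CC/C(C)=C/CC/C(C)=C/CC[C@@]1(C)O[C@H]21
F10 | step 11 | (1S,3S,4R,14S,7E,11E)-1,14:3,4-diepoxy-4,8,12-trimethylcyclotetradeca-7,11-dien-2-one | O=C2[C@H]3O[C@H]3C/C(C)=C/CC/C(C)=C/CC[C@@]1(C)O[C@H]21
F11 | step 11 | (1R,2S,3R,4R,14S,7E,11E)-1,14:3,4-diepoxy-4,8,12-trimethylcyclotetradeca-7,11-dien-2-ol | O[C@H]2[C@H]3O[C@H]3C/C(C)=C/CC/C(C)=C/CC[C@@]1(C)O[C@H]21
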